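The cyclohexane is cut into a two-carbon and a four-carbon piece. A catalytic enantioselective Diels–Alder reaction of ethyl (E)-3-methyl-4-oxobut-2-enoate with a 2-(1-acetoxy-2-silyloxyethyl)buta-1,3-diene forms C1–C6 and C2–C3 at once (C1: quaternary methyl/vinyl carbon; C2: isopropenyl-bearing CH; C4: side-chain carbon). It exploits the trans vicinal pair C1/C2, which maps onto the E alkene, and the 1,4 relationship C1/C4, the para orientation of a 2-substituted diene. Formyl and ester become vinyl and isopropenyl; C4 is relayed thermodynamically through an acyl group, and the Z allylic acetate chain is joined by Wittig reaction of the resulting α-silyloxy ketone.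

Key step: step 3

Remark on the chemistry (assumption): the diene is used racemic at its acetoxy-bearing carbon, because that carbon is later oxidised to a ketone. Compounds 7, 8 and 9 are therefore pairs of epimers at that carbon (drawn without a stereo mark there) and converge at enone 10. Ring carbons are numbered C1 (quaternary), C2 (isopropenyl-bearing), C3, C4 (side-chain-bearing), C5, C6 throughout.

Step 1
Reactants: 1 2-[(tert-butyldimethylsilyl)oxy]acetaldehyde; 2 1,4-dibromobut-2-yne
Product: 4 1-[(tert-butyldimethylsilyl)oxy]-3-methylidenepent-4-en-2-ol (racemic), via bromoallenyl carbinol 3 (not isolated)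
Conditions: In (powder, 2.2 equiv), THF/H2O, rt
Reagents that add atoms: none
Why: Barbier-type indium-mediated buta-1,3-dien-2-ylation, in which the propargylic indium species from 2 adds to the aldehyde with SE2' transposition to give allenyl bromide 3 and a second indium insertion followed by γ-protonation by water unveils the 2-substituted diene; the new carbinol centre is formed as a racemate, which is immaterial because it is later oxidised to a ketone.

Step 2
Reactants: 4 1-[(tert-butyldimethylsilyl)oxy]-3-methylidenepent-4-en-2-ol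
Product: 5 1-[(tert-butyldimethylsilyl)oxy]-3-methylidenepent-4-en-2-yl acetate (racemic)
Conditions: Ac2O, pyridine, 4-(dimethylamino)pyridine (cat.), CH2Cl2, 0 °C → rt
Reagents that add atoms: acetic anhydride, CC(=O)OC(C)=O
Why: Standard O-acylation masks the hydroxyl group against the acidic boron catalyst of the next step as an ester that the later methyllithium step removes without an extra operation.

Step 3
Reactants: 5 1-[(tert-butyldimethylsilyl)oxy]-3-methylidenepent-4-en-2-yl acetate; 6 ethyl (2E)-3-methyl-4-oxobut-2-enoate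
Product: 7 ethyl (1S,6S)-3-{1-(acetyloxy)-2-[(tert-butyldimethylsilyl)oxy]ethyl}-6-formyl-6-methylcyclohex-3-ene-1-carboxylate (both epimers at the acetoxy carbon)
Conditions: (R)-1-(2-methylphenyl)-3,3-diphenyltetrahydro-1H,3H-pyrrolo[1,2-c][1,3,2]oxazaborole (20 mol %), HN(SO2CF3)2 (16 mol %), CH2Cl2, −78 → −20 °C
Reagents that add atoms: none
Why: The step is a concerted, asynchronous normal-demand [4+2] cycloaddition of the diene with the enal, whose formyl group is bound to the protonated chiral oxazaborolidine; the closest known reaction type is the oxazaborolidinium-catalysed Diels–Alder reaction of α-substituted acroleins with 2-substituted butadienes. The cyclohexene ring is closed by intermolecular [4+2] union, suprafacial on both partners, which forms C2–C3 and C1–C6. The relative configuration of C1 and C2 (formyl trans to ester, methyl cis to ester) is fixed by the E geometry of the dienophile, and because both diene termini are unsubstituted no endo/exo question arises. The absolute configuration is set by the catalyst: in the s-trans complex held by the formyl C–H···O contact, the phenyl group of the (R)-catalyst is expected to shield the Re face of the formyl-bearing carbon, so the diene should add to its Si face. The required regioselectivity (C4 para to the formyl-bearing C1) follows from bonding of the more nucleophilic diene terminus C3 to the β-carbon C2 of the complexed enal, and is secured by the preference of the Lewis acid for the aldehyde over the ester carbonyl groups. The acetoxy-bearing carbon is not controlled and need not be.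

Step 4
Reactants: 7 ethyl (1S,6S)-3-{1-(acetyloxy)-2-[(tert-butyldimethylsilyl)oxy]ethyl}-6-formyl-6-methylcyclohex-3-ene-1-carboxylate
Product: 8 ethyl (1S,6R)-3-{1-(acetyloxy)-2-[(tert-butyldimethylsilyl)oxy]ethyl}-6-ethenyl-6-methylcyclohex-3-ene-1-carboxylate
Conditions: Ph3PCH3Br, KN(SiMe3)2, THF, −78 → 0 °C
Reagents that add atoms: methyltriphenylphosphonium bromide, C[P+](c1ccccc1)(c1ccccc1)c1ccccc1.[Br-]
Why: Wittig methylenation of the non-enolisable neopentyl aldehyde, which is far more electrophilic toward the ylide than the two ester groups, installs the vinyl group without touching a stereocentre.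

Step 5
Reactants: 8 ethyl (1S,6R)-3-{1-(acetyloxy)-2-[(tert-butyldimethylsilyl)oxy]ethyl}-6-ethenyl-6-methylcyclohex-3-ene-1-carboxylate
Product: 9 2-[(tert-butyldimethylsilyl)oxy]-1-[(4R,5S)-4-ethenyl-5-(2-hydroxypropan-2-yl)-4-methylcyclohex-1-en-1-yl]ethan-1-ol (both carbinol epimers)
Conditions: MeLi (6 equiv), CeCl3, THF, −78 → 0 °C; then H2O
Reagents that add atoms: methyllithium, [Li]C
Why: Twofold addition of the methyl organocerium reagent to the ethyl ester gives the tertiary alcohol that is the isopropenyl precursor while the same reagent cleaves the acetate, its low basicity leaving the adjacent ring stereocentre untouched.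

Step 6
Reactants: 9 2-[(tert-butyldimethylsilyl)oxy]-1-[(4R,5S)-4-ethenyl-5-(2-hydroxypropan-2-yl)-4-methylcyclohex-1-en-1-yl]ethan-1-ol
Product: 10 2-[(tert-butyldimethylsilyl)oxy]-1-[(4R,5S)-4-ethenyl-5-(2-hydroxypropan-2-yl)-4-methylcyclohex-1-en-1-yl]ethan-1-one
Conditions: 1,1,1-triacetoxy-1,1-dihydro-1,2-benziodoxol-3(1H)-one, CH2Cl2, 0 °C → rt
Reagents that add atoms: none
Why: Oxidation of the secondary allylic alcohol by the hypervalent iodine reagent gives the enone and erases the uncontrolled carbinol centre, the tertiary alcohol being inert.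

Step 7
Reactants: 10 2-[(tert-butyldimethylsilyl)oxy]-1-[(4R,5S)-4-ethenyl-5-(2-hydroxypropan-2-yl)-4-methylcyclohex-1-en-1-yl]ethan-1-one
Product: 13 2-[(tert-butyldimethylsilyl)oxy]-1-[(1S,3S,4R)-4-ethenyl-3-(2-hydroxypropan-2-yl)-4-methylcyclohexyl]ethan-1-one, via copper enolate 11 (not isolated), via C4-epimeric ketone 12 (not isolated)
Conditions: [(Ph3P)CuH]6 (0.5 equiv), toluene, H2O (2 equiv), rt; then 1,8-diazabicyclo[5.4.0]undec-7-ene (cat.), CH2Cl2, rt
Reagents that add atoms: none
Why: Conjugate reduction by the copper hydride (1,4-hydride addition that spares the isolated vinyl group, the silyl ether and the free alcohol) gives a copper enolate whose protonation and base equilibration should place the acyl group at C4 equatorial and cis to the C2 substituent, so that the C4 stereocentre is set under thermodynamic control relayed from C1 and C2.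

Step 8
Reactants: 13 2-[(tert-butyldimethylsilyl)oxy]-1-[(1S,3S,4R)-4-ethenyl-3-(2-hydroxypropan-2-yl)-4-methylcyclohexyl]ethan-1-one
Product: 14 2-[(tert-butyldimethylsilyl)oxy]-1-[(1S,3R,4R)-4-ethenyl-4-methyl-3-(prop-1-en-2-yl)cyclohexyl]ethan-1-one
Conditions: methyl N-(triethylammoniosulfonyl)carbamate, toluene, 60 °C
Reagents that add atoms: none
Why: Syn-elimination (Ei) of the tertiary sulfamate ester should give the isopropenyl group, because abstraction of one of six methyl hydrogens is favoured statistically and sterically over the single ring hydrogen at C2, whose loss would create a tetrasubstituted alkene with severe allylic strain against the quaternary C1.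

Step 9
Reactants: 15 (3S)-3-hydroxyoxolan-2-one
Product: 16 (3S)-4-methylpentane-1,3,4-triol
Conditions: MeMgBr (4 equiv), THF, 0 °C → rt; then H2O
Reagents that add atoms: methylmagnesium bromide, C[Mg]Br
Why: Double Grignard addition to the lactone carbonyl (after deprotonation of the hydroxyl group) opens the ring to the gem-dimethyl carbinol, and the stereocentre, bought from the chiral pool, is not touched.

Step 10
Reactants: 16 (3S)-4-methylpentane-1,3,4-triol
Product: 17 2-[(4S)-2,2,5,5-tetramethyl-1,3-dioxolan-4-yl]ethan-1-ol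
Conditions: 2,2-dimethoxypropane, p-toluenesulfonic acid (cat.), acetone, rt
Reagents that add atoms: 2,2-dimethoxypropane, COC(C)(C)OC
Why: Acetalisation under thermodynamic control should select the five-membered 1,3-dioxolane of the vicinal secondary/tertiary diol over the six-membered acetal that would include the primary hydroxyl group, which stays free.

Step 11
Reactants: 17 2-[(4S)-2,2,5,5-tetramethyl-1,3-dioxolan-4-yl]ethan-1-ol
Product: 18 (4S)-4-(2-iodoethyl)-2,2,5,5-tetramethyl-1,3-dioxolane
Conditions: I2, PPh3, imidazole, CH2Cl2, 0 °C → rt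
Reagents that add atoms: iodine, II
Why: Appel-type iodination of the primary alcohol proceeds by SN2 displacement of the alkoxyphosphonium ion, and imidazole scavenges the acid so that the acetonide survives.

Step 12
Reactants: 18 (4S)-4-(2-iodoethyl)-2,2,5,5-tetramethyl-1,3-dioxolane
Product: 19 triphenyl{2-[(4S)-2,2,5,5-tetramethyl-1,3-dioxolan-4-yl]ethyl}phosphonium iodide
Conditions: PPh3, MeCN, reflux
Reagents that add atoms: triphenylphosphine, c1ccc(cc1)P(c1ccccc1)c1ccccc1
Why: SN2 quaternisation of triphenylphosphine by the unhindered primary iodide gives the phosphonium salt without affecting the stereocentre.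

Step 13
Reactants: 19 triphenyl{2-[(4S)-2,2,5,5-tetramethyl-1,3-dioxolan-4-yl]ethyl}phosphonium iodide; 14 2-[(tert-butyldimethylsilyl)oxy]-1-[(1S,3R,4R)-4-ethenyl-4-methyl-3-(prop-1-en-2-yl)cyclohexyl]ethan-1-one
Product: 21 tert-butyl({(2Z)-2-[(1S,3R,4R)-4-ethenyl-4-methyl-3-(prop-1-en-2-yl)cyclohexyl]-4-[(4S)-2,2,5,5-tetramethyl-1,3-dioxolan-4-yl]but-2-en-1-yl}oxy)dimethylsilane, via phosphorus ylide 20 (not isolated)
Conditions: 19, KN(SiMe3)2, THF, −78 → 0 °C; then 14, −78 °C → rt
Reagents that add atoms: none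
Why: Wittig reaction of a non-stabilised ylide with an α-silyloxy ketone, a combination known to place the ylide carbon chain cis to the oxygenated methylene group (here the Z alkene), joins the two fragments, while the equatorial C4 centre next to the ketone is the thermodynamically preferred one and the dioxolane centre is remote.

Step 14
Reactants: 21 tert-butyl({(2Z)-2-[(1S,3R,4R)-4-ethenyl-4-methyl-3-(prop-1-en-2-yl)cyclohexyl]-4-[(4S)-2,2,5,5-tetramethyl-1,3-dioxolan-4-yl]but-2-en-1-yl}oxy)dimethylsilane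
Product: 22 (2Z,5S)-2-[(1S,3R,4R)-4-ethenyl-4-methyl-3-(prop-1-en-2-yl)cyclohexyl]-6-methylhept-2-ene-1,5,6-triol
Conditions: camphor-10-sulfonic acid (cat.), MeOH, rt
Reagents that add atoms: none
Why: Acid-catalysed methanolysis removes the primary silyl ether and transacetalises the acetonide in one operation under conditions too mild to ionise the allylic alcohol or hydrate the alkenes.

Step 15
Reactants: 22 (2Z,5S)-2-[(1S,3R,4R)-4-ethenyl-4-methyl-3-(prop-1-en-2-yl)cyclohexyl]-6-methylhept-2-ene-1,5,6-triol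
Product: 23 (2Z,5S)-2-[(1S,3R,4R)-4-ethenyl-4-methyl-3-(prop-1-en-2-yl)cyclohexyl]-5,6-dihydroxy-6-methylhept-2-en-1-yl acetate
Conditions: AcCl (1.05 equiv), 2,4,6-trimethylpyridine, CH2Cl2, −78 °C
Reagents that add atoms: acetyl chloride, CC(=O)Cl
Why: Kinetically selective O-acylation of the unhindered primary allylic hydroxyl group over the hindered secondary and the tertiary hydroxyl groups should complete the target.

Compound list
1 | 2-[(tert-butyldimethylsilyl)oxy]acetaldehyde | O=CCO[Si](C)(C)C(C)(C)C | starting material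
2 | 1,4-dibromobut-2-yne | BrCC#CCBr | starting material
3 | 3-(bromomethyl)-1-[(tert-butyldimethylsilyl)oxy]penta-3,4-dien-2-ol | C=C=C(CBr)C(O)CO[Si](C)(C)C(C)(C)C | intermediate (not isolated)
4 | 1-[(tert-butyldimethylsilyl)oxy]-3-methylidenepent-4-en-2-ol (racemic) | C=CC(=C)C(O)CO[Si](C)(C)C(C)(C)C | intermediate
5 | 1-[(tert-butyldimethylsilyl)oxy]-3-methylidenepent-4-en-2-yl acetate (racemic) | C=CC(=C)C(OC(C)=O)CO[Si](C)(C)C(C)(C)C | intermediate
6 | ethyl (2E)-3-methyl-4-oxobut-2-enoate | CCOC(=O)/C=C(\C)C=O | starting material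
7 | ethyl (1S,6S)-3-{1-(acetyloxy)-2-[(tert-butyldimethylsilyl)oxy]ethyl}-6-formyl-6-methylcyclohex-3-ene-1-carboxylate (epimers at the acetoxy carbon) | O=C[C@@]1(C)CC=C(C(OC(C)=O)CO[Si](C)(C)C(C)(C)C)C[C@@H]1C(=O)OCC | intermediate
8 | ethyl (1S,6R)-3-{1-(acetyloxy)-2-[(tert-butyldimethylsilyl)oxy]ethyl}-6-ethenyl-6-methylcyclohex-3-ene-1-carboxylate (epimers at the acetoxy carbon) | C=C[C@@]1(C)CC=C(C(OC(C)=O)CO[Si](C)(C)C(C)(C)C)C[C@@H]1C(=O)OCC | intermediate
9 | 2-[(tert-butyldimethylsilyl)oxy]-1-[(4R,5S)-4-ethenyl-5-(2-hydroxypropan-2-yl)-4-methylcyclohex-1-en-1-yl]ethan-1-ol (carbinol epimers) | C=C[C@@]1(C)CC=C(C(O)CO[Si](C)(C)C(C)(C)C)C[C@@H]1C(C)(C)O | intermediate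
10 | 2-[(tert-butyldimethylsilyl)oxy]-1-[(4R,5S)-4-ethenyl-5-(2-hydroxypropan-2-yl)-4-methylcyclohex-1-en-1-yl]ethan-1-one | C=C[C@@]1(C)CC=C(C(=O)CO[Si](C)(C)C(C)(C)C)C[C@@H]1C(C)(C)O | intermediate
11 | copper enolate of ketone 13 (exocyclic enolate at C4) | C=C[C@@]1(C)CCC(=C(O[Cu])CO[Si](C)(C)C(C)(C)C)C[C@@H]1C(C)(C)O | intermediate (not isolated)
12 | 2-[(tert-butyldimethylsilyl)oxy]-1-[(1R,3S,4R)-4-ethenyl-3-(2-hydroxypropan-2-yl)-4-methylcyclohexyl]ethan-1-one (C4 epimer of 13) | C=C[C@@]1(C)CC[C@@H](C(=O)CO[Si](C)(C)C(C)(C)C)C[C@@H]1C(C)(C)O | intermediate (not isolated)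
13 | 2-[(tert-butyldimethylsilyl)oxy]-1-[(1S,3S,4R)-4-ethenyl-3-(2-hydroxypropan-2-yl)-4-methylcyclohexyl]ethan-1-one | C=C[C@@]1(C)CC[C@H](C(=O)CO[Si](C)(C)C(C)(C)C)C[C@@H]1C(C)(C)O | intermediate
14 | 2-[(tert-butyldimethylsilyl)oxy]-1-[(1S,3R,4R)-4-ethenyl-4-methyl-3-(prop-1-en-2-yl)cyclohexyl]ethan-1-one | C=C[C@@]1(C)CC[C@H](C(=O)CO[Si](C)(C)C(C)(C)C)C[C@@H]1C(=C)C | intermediate
15 | (3S)-3-hydroxyoxolan-2-one ((S)-α-hydroxy-γ-butyrolactone) | O=C1OCC[C@@H]1O | starting material
16 | (3S)-4-methylpentane-1,3,4-triol | OCC[C@H](O)C(C)(C)O | intermediate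
17 | 2-[(4S)-2,2,5,5-tetramethyl-1,3-dioxolan-4-yl]ethan-1-ol | OCC[C@@H]1OC(C)(C)OC1(C)C | intermediate
18 | (4S)-4-(2-iodoethyl)-2,2,5,5-tetramethyl-1,3-dioxolane | ICC[C@@H]1OC(C)(C)OC1(C)C | intermediate
19 | triphenyl{2-[(4S)-2,2,5,5-tetramethyl-1,3-dioxolan-4-yl]ethyl}phosphonium iodide | [I-].c1ccccc1[P+](c1ccccc1)(c1ccccc1)CC[C@@H]1OC(C)(C)OC1(C)C | intermediate
20 | triphenyl{2-[(4S)-2,2,5,5-tetramethyl-1,3-dioxolan-4-yl]ethylidene}phosphorane | c1ccccc1P(c1ccccc1)(c1ccccc1)=CC[C@@H]1OC(C)(C)OC1(C)C | intermediate (not isolated)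
21 | tert-butyl({(2Z)-2-[(1S,3R,4R)-4-ethenyl-4-methyl-3-(prop-1-en-2-yl)cyclohexyl]-4-[(4S)-2,2,5,5-tetramethyl-1,3-dioxolan-4-yl]but-2-en-1-yl}oxy)dimethylsilane | C=C[C@@]1(C)CC[C@H](/C(=C/C[C@@H]2OC(C)(C)OC2(C)C)CO[Si](C)(C)C(C)(C)C)C[C@@H]1C(=C)C | intermediate
22 | (2Z,5S)-2-[(1S,3R,4R)-4-ethenyl-4-methyl-3-(prop-1-en-2-yl)cyclohexyl]-6-methylhept-2-ene-1,5,6-triol | C=C[C@@]1(C)CC[C@H](/C(=C/C[C@H](O)C(C)(C)O)CO)C[C@@H]1C(=C)C | intermediate
23 | (2Z,5S)-2-[(1S,3R,4R)-4-ethenyl-4-methyl-3-(prop-1-en-2-yl)cyclohexyl]-5,6-dihydroxy-6-methylhept-2-en-1-yl acetate | C=C[C@@]1(C)CC[C@H](/C(=C/C[C@H](O)C(C)(C)O)COC(C)=O)C[C@@H]1C(=C)C | target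

Total step count: 15. Longest linear sequence: 11 steps (steps 1–8 and 13–15); the side-chain fragment takes steps 9–12.

Steps most likely to fail

Step 3 (key cycloaddition). The inductively deactivated 2-substituent may direct only weakly to the para adduct. The acidic catalyst may ionise the allylic acetate of the diene. Enantioface control with this β-carboxy enal may be lower than, or opposite to, the model; an opposite sense alone is answered by the (S)-catalyst. The fallback uses a strongly para-directing, acid-stable diene and attaches the oxygenated two-carbon unit afterwards. It sets out from dienophile 6 and comes back to the route at diol 9. But-3-en-2-one is silylated (i-Pr3SiOSO2CF3, Et3N) to 2-[(triisopropylsilyl)oxy]buta-1,3-diene F1. The same catalysed Diels–Alder reaction with 6 gives the silyl enol ether adduct ethyl (1S,6S)-6-formyl-6-methyl-3-[(triisopropylsilyl)oxy]cyclohex-3-ene-1-carboxylate F2. Wittig methylenation as in step 4 gives the vinyl ester F3, and MeLi/CeCl3 as in step 5 gives the tertiary alcohol F4. CsF and PhN(SO2CF3)2 convert the silyl enol ether regiospecifically into the enol triflate F5. A Nozaki–Hiyama–Kishi coupling of F5 with aldehyde 1 (CrCl2, NiCl2 cat., DMF) then gives 9.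

Step 13 (Wittig union). Olefination of the α-branched, enolisable ketone may be slow, and the Z selectivity known for α-oxygenated methyl ketones may erode with the bulky cyclohexyl group. The fallback is a Horner–Wittig sequence with separation of the adducts and stereospecific elimination. It sets out from 19 and 14 and comes back at 21. Aqueous NaOH hydrolyses 19, with loss of benzene, to diphenyl{2-[(4S)-2,2,5,5-tetramethyl-1,3-dioxolan-4-yl]ethyl}phosphine oxide F6. Its lithio derivative (n-BuLi, THF, −78 °C) adds to 14 to give four β-hydroxy phosphine oxides. The (2S,3R) adduct F7 and the (2R,3S) adduct F8 bring the silyloxymethyl group and the chain together on syn-elimination. They are separated by chromatography from the (2S,3S) adduct F9 and the (2R,3R) adduct F10, which are discarded. NaH in DMF then eliminates diphenylphosphinate from F7 and F8 in a syn fashion to give 21 as a single alkene isomer.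

Step 8 (dehydration). Elimination toward the ring could give the isopropylidene isomer, and the acidic by-product could migrate the new double bond. The fallback builds the isopropenyl group by carbonyl methylenation, which has no regiochemical choice. It sets out from 8 and comes back at 14. Me3SiCH2Li (excess, pentane/THF, then MeOH) stops at the ketone stage and also removes the acetate, giving the methyl ketone 1-[(1S,6R)-3-{2-[(tert-butyldimethylsilyl)oxy]-1-hydroxyethyl}-6-ethenyl-6-methylcyclohex-3-en-1-yl]ethan-1-one F11. Wittig methylenation (Ph3P=CH2, excess) gives the isopropenyl carbinol F12. Oxidation as in step 6 gives the enone F13. Conjugate reduction and equilibration as in step 7, through the copper enolate F14 and the C4-epimeric ketone F15, give 14.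

Further compounds
F1 | step 3 | 2-[(triisopropylsilyl)oxy]buta-1,3-diene | C=CC(=C)O[Si](C(C)C)(C(C)C)C(C)C
F2 | step 3 | ethyl (1S,6S)-6-formyl-6-methyl-3-[(triisopropylsilyl)oxy]cyclohex-3-ene-1-carboxylate | O=C[C@@]1(C)CC=C(O[Si](C(C)C)(C(C)C)C(C)C)C[C@@H]1C(=O)OCC
F3 | step 3 | ethyl (1S,6R)-6-ethenyl-6-methyl-3-[(triisopropylsilyl)oxy]cyclohex-3-ene-1-carboxylate | C=C[C@@]1(C)CC=C(O[Si](C(C)C)(C(C)C)C(C)C)C[C@@H]1C(=O)OCC
F4 | step 3 | 2-{(1S,6R)-6-ethenyl-6-methyl-3-[(triisopropylsilyl)oxy]cyclohex-3-en-1-yl}propan-2-ol | C=C[C@@]1(C)CC=C(O[Si](C(C)C)(C(C)C)C(C)C)C[C@@H]1C(C)(C)O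
F5 | step 3 | (4R,5S)-4-ethenyl-5-(2-hydroxypropan-2-yl)-4-methylcyclohex-1-en-1-yl trifluoromethanesulfonate | C=C[C@@]1(C)CC=C(OS(=O)(=O)C(F)(F)F)C[C@@H]1C(C)(C)O
F6 | step 13 | diphenyl{2-[(4S)-2,2,5,5-tetramethyl-1,3-dioxolan-4-yl]ethyl}phosphine oxide | O=P(c1ccccc1)(c1ccccc1)CC[C@@H]1OC(C)(C)OC1(C)C
F7 | step 13 | (2S,3R)-1-[(tert-butyldimethylsilyl)oxy]-3-(diphenylphosphoryl)-2-[(1S,3R,4R)-4-ethenyl-4-methyl-3-(prop-1-en-2-yl)cyclohexyl]-4-[(4S)-2,2,5,5-tetramethyl-1,3-dioxolan-4-yl]butan-2-ol | C=C[C@@]1(C)CC[C@H]([C@](O)(CO[Si](C)(C)C(C)(C)C)[C@@H](CC[C@@H]2OC(C)(C)OC2(C)C)P(=O)(c2ccccc2)c2ccccc2)C[C@@H]1C(=C)C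
F8 | step 13 | (2R,3S) diastereomer of F7 | C=C[C@@]1(C)CC[C@H]([C@@](O)(CO[Si](C)(C)C(C)(C)C)[C@H](CC[C@@H]2OC(C)(C)OC2(C)C)P(=O)(c2ccccc2)c2ccccc2)C[C@@H]1C(=C)C
F9 | step 13 | (2S,3S) diastereomer of F7 | C=C[C@@]1(C)CC[C@H]([C@](O)(CO[Si](C)(C)C(C)(C)C)[C@H](CC[C@@H]2OC(C)(C)OC2(C)C)P(=O)(c2ccccc2)c2ccccc2)C[C@@H]1C(=C)C
F10 | step 13 | (2R,3R) diastereomer of F7 | C=C[C@@]1(C)CC[C@H]([C@@](O)(CO[Si](C)(C)C(C)(C)C)[C@@H](CC[C@@H]2OC(C)(C)OC2(C)C)P(=O)(c2ccccc2)c2ccccc2)C[C@@H]1C(=C)C
F11 | step 8 | 1-[(1S,6R)-3-{2-[(tert-butyldimethylsilyl)oxy]-1-hydroxyethyl}-6-ethenyl-6-methylcyclohex-3-en-1-yl]ethan-1-one (carbinol epimers) | C=C[C@@]1(C)CC=C(C(O)CO[Si](C)(C)C(C)(C)C)C[C@@H]1C(C)=O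
F12 | step 8 | 2-[(tert-butyldimethylsilyl)oxy]-1-[(4R,5R)-4-ethenyl-4-methyl-5-(prop-1-en-2-yl)cyclohex-1-en-1-yl]ethan-1-ol (carbinol epimers) | C=C[C@@]1(C)CC=C(C(O)CO[Si](C)(C)C(C)(C)C)C[C@@H]1C(=C)C
F13 | step 8 | 2-[(tert-butyldimethylsilyl)oxy]-1-[(4R,5R)-4-ethenyl-4-methyl-5-(prop-1-en-2-yl)cyclohex-1-en-1-yl]ethan-1-one | C=C[C@@]1(C)CC=C(C(=O)CO[Si](C)(C)C(C)(C)C)C[C@@H]1C(=C)C
F14 | step 8 | copper enolate of ketone 14 (exocyclic enolate at C4) | C=C[C@@]1(C)CCC(=C(O[Cu])CO[Si](C)(C)C(C)(C)C)C[C@@H]1C(=C)C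
F15 | step 8 | 2-[(tert-butyldimethylsilyl)oxy]-1-[(1R,3R,4R)-4-ethenyl-4-methyl-3-(prop-1-en-2-yl)cyclohexyl]ethan-1-one (C4 epimer of 14) | C=C[C@@]1(C)CC[C@@H](C(=O)CO[Si](C)(C)C(C)(C)C)C[C@@H]1C(=C)C
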